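A direct plan would dimerise (E)-3-(4-methoxy-3-methyl-2-oxo-2H-pyran-6-yl)but-2-enoic acid A1 head-to-head: esterification of two molecules onto naphthalene-1,8-diol would give the diester A2, irradiation would close the cyclobutane to the cyclic diester A3, and saponification would release the diacid. Its weakest steps would be:
(a) the [2+2] photodimerisation, which would have to join two fully substituted β-carbons carrying photoactive 2-pyranones and would depend on stacking of the two arms within about 4 Å;
(b) the attachment and removal of the template, two steps that would add no skeletal complexity;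
(c) the hydroxide ester cleavages beside two 2-pyranone lactones and two epimerisable α-carbons, where ring opening and cis-to-trans epimerisation would compete.

With the ring numbered C1, C2 (carboxyl-bearing) and C3, C4 (methyl- and pyranone-bearing), the route cuts C1–C4 and C2–C3 and postpones both pyranones. Dimethylmaleic anhydride supplies C3/C4 with their methyls and the two acyl carbons that become C6 of the pyranones; 2,5-dimethoxy-2,5-dihydrofuran supplies C1/C2 with masked carboxyls. Their crossed [2+2] photocycloaddition closes the cyclobutane and sets all four stereocentres at once: each five-membered ring enforces one cis pair, and the anti ring fusion places the future carboxyls cis to the methyls. The mirror plane through the C1–C2 and C3–C4 midpoints then lets both pyranones be built two-directionally. No template, crystal packing or ester saponification is needed.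

Key step: step 1

Remark on the chemistry: commercial 2 is a cis/trans mixture at its acetal carbons, so compounds 3–10 would be carried as mixtures of acetal epimers (7 also as a mixture at its carbinol and C2 centres). All of these centres disappear in steps 5 and 7, and the SMILES leave them undefined.

Step 1
Reactants: 1 2,3-dimethylmaleic anhydride (3,4-dimethylfuran-2,5-dione); 2 2,5-dimethoxy-2,5-dihydrofuran (cis/trans mixture)
Product: 3 3,5-dimethoxy-1,7-dimethyl-4,9-dioxatricyclo[5.3.0.0(2,6)]decane-8,10-dione, the cis-anti-cis adduct (cyclobutane with the anhydride cis-fused on one face and the 2,5-dimethoxytetrahydrofuran cis-fused on the other; methyls on the tetrahydrofuran face)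
Conditions: hν (300 nm, Pyrex), acetone (solvent and triplet sensitiser), 2 in fivefold excess, 10 °C, N2; unreacted 2 recovered by distillation
Reagents that add atoms: none
Why: This is a crossed [2+2] photocycloaddition of a cyclic ene-dicarbonyl with a cyclic cis-alkene, a pure addition in which every atom of 1 and of one molecule of 2 ends up in 3: acetone-sensitised triplet 1 adds to the C3=C4 bond of 2 to give a 1,4-biradical (tertiary α-acyl radical and secondary ring radical), which after intersystem crossing closes the four-membered ring by radical recombination, forming C2–C3 and C4–C1 of the target ring. The anhydride ring holds the two quaternary centres cis (carbonyls on one face, methyls on the other) and the dihydrofuran ring holds C1/C2 cis, so neither pair can scramble in the biradical. The ring fusion should be anti, because closure with both five-membered rings on the same face of the new cyclobutane is the more crowded path, as generally found for photoadducts of maleic anhydrides with cycloalkenes; this places the acetal carbons (future carboxyls) cis to the methyls and trans to the acyl carbons (future pyranones). The step needs cross-addition over homodimerisation of 1, secured by the fivefold excess of the non-absorbing partner 2, and cycloaddition over hydrogen abstraction, favoured by the π,π* character of the anhydride triplet and by fast energy transfer from acetone to 1.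

Step 2
Reactants: 3 the cis-anti-cis anhydride bis-acetal
Product: 4 (2,4-dimethoxy-6,7-dimethyl-3-oxabicyclo[3.2.0]heptane-6,7-diyl)dimethanol (hydroxymethyls cis to each other and exo, methyls endo)
Conditions: LiAlH4 (3 equiv), THF, 0 °C → reflux; H2O/aq NaOH work-up
Reagents that add atoms: none
Why: Hydride reduction of the cyclic anhydride (via the lactone) gives the 1,4-diol, while the acetals are inert to LiAlH4 and none of the ring stereocentres can epimerise.

Step 3
Reactants: 4 the diol bis-acetal
Product: 5 2,4-dimethoxy-6,7-dimethyl-3-oxabicyclo[3.2.0]heptane-6,7-dicarbaldehyde (formyls cis, exo)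
Conditions: (COCl)2 (3 equiv), DMSO (6 equiv), CH2Cl2, −78 °C; then Et3N (8 equiv), −78 → 0 °C
Reagents that add atoms: none
Why: Swern oxidation converts both neopentyl hydroxyls into alkoxysulfonium ions before base is added, so the dialdehyde forms instead of a lactol or lactone, and the formyl groups on quaternary carbons have no α-hydrogen for epimerisation or self-aldol.

Step 4
Reactants: 5 the dialdehyde; 6 methyl 2-methyl-3-oxobutanoate (2.4 equiv)
Product: 7 dimethyl 5,5'-(2,4-dimethoxy-6,7-dimethyl-3-oxabicyclo[3.2.0]heptane-6,7-diyl)bis(5-hydroxy-2-methyl-3-oxopentanoate) (diastereomer mixture)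
Conditions: 6, LiN(i-Pr)2 (5.0 equiv), THF, 0 °C, 30 min; then 5, −78 °C, 1 h; AcOH, −78 °C
Reagents that add atoms: none
Why: In this two-directional Huckin–Weiler dianion aldol addition the γ-carbanion of the acetoacetate dianion adds to each non-enolisable aldehyde at −78 °C, and the new carbinol and C2 stereocentres, formed unselectively, are all erased in step 5.

Step 5
Reactants: 7 the bis(δ-hydroxy-β-keto ester)
Product: 9 6,6'-(2,4-dimethoxy-6,7-dimethyl-3-oxabicyclo[3.2.0]heptane-6,7-diyl)bis(4-hydroxy-3-methyl-2H-pyran-2-one), via bis-diketo ester 8 (not isolated)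
Conditions: Dess–Martin periodinane (2.6 equiv), CH2Cl2, 0 °C → rt; aq NaHCO3 wash, crude; then DBU (4 equiv), THF, rt; cold 0.5 M citric acid work-up
Reagents that add atoms: none
Why: Dess–Martin oxidation gives the bis(3,5-diketo ester), and DBU then closes each arm by 6-exo-trig attack of the C5 enolate oxygen on the ester (lactonisation with loss of methanol) to the 4-hydroxy-2-pyranone anion, a thermodynamic sink; because both 1,4-related ketones are held as diketonates under excess base, they should not act as electrophiles toward the neighbouring arm.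

Step 6
Reactants: 9 the bis(4-hydroxy-2-pyranone)
Product: 10 6,6'-(2,4-dimethoxy-6,7-dimethyl-3-oxabicyclo[3.2.0]heptane-6,7-diyl)bis(4-methoxy-3-methyl-2H-pyran-2-one)
Conditions: Me2SO4 (2.6 equiv), K2CO3 (4 equiv), acetone, rt → 40 °C
Reagents that add atoms: dimethyl sulfate, COS(=O)(=O)OC
Why: O-Alkylation of the vinylogous acids (as potassium salts) with the hard electrophile dimethyl sulfate should give the 4-methoxy-2-pyranone regioisomer on both rings, the acetals being inert to base.

Step 7
Reactants: 10 the bis(4-methoxy-2-pyranone) bis-acetal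
Product: 12 (1R,2S,3R,4S)-3,4-bis(4-methoxy-3-methyl-2-oxo-2H-pyran-6-yl)-3,4-dimethylcyclobutane-1,2-dicarboxylic acid (meso; CNP0574758.1), via dialdehyde 11 (not isolated)
Conditions: 1 M HCl, THF/H2O (1:1), rt; then NaClO2 (6 equiv), NaH2PO4, 2-methyl-2-butene (20 equiv), t-BuOH/H2O, 0 °C → rt; acidify to pH 2
Reagents that add atoms: water, O; sodium chlorite, [Na+].[O-]Cl=O
Why: Acid hydrolysis of the cyclic bis-acetal releases the cis-dialdehyde, held as its cyclic hydrate and so protected from epimerisation, and Pinnick (Lindgren) oxidation at about pH 4 then gives the cis-diacid without touching the 2-pyranone lactones or the methyl enol ethers, so the configuration set in step 1 is carried unchanged into the target.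

Compound list
1 | 2,3-dimethylmaleic anhydride | CC1=C(C)C(=O)OC1=O | starting material
2 | 2,5-dimethoxy-2,5-dihydrofuran (cis/trans mixture) | COC1C=CC(OC)O1 | starting material
3 | 3,5-dimethoxy-1,7-dimethyl-4,9-dioxatricyclo[5.3.0.0(2,6)]decane-8,10-dione (cis-anti-cis; acetal epimers) | O=C3[C@@]1(C)[C@H](C(OC)O5)[C@H](C5OC)[C@@]1(C)C(=O)O3 | intermediate
4 | (2,4-dimethoxy-6,7-dimethyl-3-oxabicyclo[3.2.0]heptane-6,7-diyl)dimethanol (hydroxymethyls exo) | OC[C@@]1(C)[C@H](C(OC)O5)[C@H](C5OC)[C@@]1(C)CO | intermediate
5 | 2,4-dimethoxy-6,7-dimethyl-3-oxabicyclo[3.2.0]heptane-6,7-dicarbaldehyde (formyls exo) | O=C[C@@]1(C)[C@H](C(OC)O5)[C@H](C5OC)[C@@]1(C)C=O | intermediate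
6 | methyl 2-methyl-3-oxobutanoate | COC(=O)C(C)C(C)=O | starting material
7 | dimethyl 5,5'-(2,4-dimethoxy-6,7-dimethyl-3-oxabicyclo[3.2.0]heptane-6,7-diyl)bis(5-hydroxy-2-methyl-3-oxopentanoate) (diastereomer mixture) | COC(=O)C(C)C(=O)CC(O)[C@@]1(C)[C@H](C(OC)O5)[C@H](C5OC)[C@@]1(C)C(O)CC(=O)C(C)C(=O)OC | intermediate
8 | dimethyl 5,5'-(2,4-dimethoxy-6,7-dimethyl-3-oxabicyclo[3.2.0]heptane-6,7-diyl)bis(2-methyl-3,5-dioxopentanoate) (not isolated) | COC(=O)C(C)C(=O)CC(=O)[C@@]1(C)[C@H](C(OC)O5)[C@H](C5OC)[C@@]1(C)C(=O)CC(=O)C(C)C(=O)OC | intermediate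
9 | 6,6'-(2,4-dimethoxy-6,7-dimethyl-3-oxabicyclo[3.2.0]heptane-6,7-diyl)bis(4-hydroxy-3-methyl-2H-pyran-2-one) | Oc1cc([C@@]2(C)[C@H](C(OC)O5)[C@H](C5OC)[C@@]2(C)c2cc(O)c(C)c(=O)o2)oc(=O)c1C | intermediate
10 | 6,6'-(2,4-dimethoxy-6,7-dimethyl-3-oxabicyclo[3.2.0]heptane-6,7-diyl)bis(4-methoxy-3-methyl-2H-pyran-2-one) | COc1cc([C@@]2(C)[C@H](C(OC)O5)[C@H](C5OC)[C@@]2(C)c2cc(OC)c(C)c(=O)o2)oc(=O)c1C | intermediate
11 | 3,4-bis(4-methoxy-3-methyl-2-oxo-2H-pyran-6-yl)-3,4-dimethylcyclobutane-1,2-dicarbaldehyde (formyls cis to each other and to the methyls; present as cyclic hydrate; not isolated) | COc1cc([C@@]2(C)[C@H](C=O)[C@H](C=O)[C@@]2(C)c2cc(OC)c(C)c(=O)o2)oc(=O)c1C | intermediate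
12 | (1R,2S,3R,4S)-3,4-bis(4-methoxy-3-methyl-2-oxo-2H-pyran-6-yl)-3,4-dimethylcyclobutane-1,2-dicarboxylic acid (meso) | COc1cc([C@@]2(C)[C@H](C(=O)O)[C@H](C(=O)O)[C@@]2(C)c2cc(OC)c(C)c(=O)o2)oc(=O)c1C | target

Total step count: 7. Longest linear sequence: 7 steps (1 → 3 → 4 → 5 → 7 → 9 → 10 → 12).

Steps most likely to fail

Step 1. Hydrogen abstraction from the doubly oxygenated allylic C–H bonds of 2 by the excited sensitiser or anhydride, together with homodimerisation of 1, could outrun the crossed cycloaddition. Fallback, from 1 back to 4: the same triplet cycloaddition would be run with cis-3,4-dichlorocyclobutene, which has no acetal C–H, to give 5,6-dichloro-2,3-dimethylbicyclo[2.2.0]hexane-2,3-dicarboxylic anhydride F1 (anhydride exo). Zinc dust in AcOH/Et2O would eliminate the vicinal chlorides to 2,3-dimethylbicyclo[2.2.0]hex-5-ene-2,3-dicarboxylic anhydride F2, and LiAlH4 in THF would reduce this to (2,3-dimethylbicyclo[2.2.0]hex-5-ene-2,3-diyl)dimethanol F3. Ozonolysis (O3, CH2Cl2/MeOH, −78 °C; Me2S) would then unzip the cyclobutene of this easier-to-build bicyclic skeleton to 3,4-bis(hydroxymethyl)-3,4-dimethylcyclobutane-1,2-dicarbaldehyde F4, which HC(OMe)3/MeOH/pyridinium tosylate would close to the cyclic bis-acetal 4.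

Step 4. After the first addition the alkoxide could add to the neighbouring aldehyde and hold it as a lactolate (or pass hydride in a Cannizzaro–Tishchenko manner), so that the second arm is not installed. Fallback, from 3 back to 8, staying at the acyl oxidation level: NaOMe/MeOH then MeI/DMF would open and esterify the anhydride to dimethyl 2,4-dimethoxy-6,7-dimethyl-3-oxabicyclo[3.2.0]heptane-6,7-dicarboxylate F5. MeNH(OMe)·HCl with i-PrMgCl in THF would convert it into the bis-Weinreb amide N6,N7,2,4-tetramethoxy-N6,N7,6,7-tetramethyl-3-oxabicyclo[3.2.0]heptane-6,7-dicarboxamide F6. The dianion of 6 would then add once to each amide through chelated tetrahedral intermediates, which reveal no ketone and no acidic methylene until work-up and so cannot attack the neighbouring acyl group in a Dieckmann manner. Acidic work-up would give the bis-diketo ester 8, which would enter the DBU stage of step 5.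

Step 5. Under base the two 1,4-related triketide arms could condense with each other (aldol or Knoevenagel closure of a five-membered ring) instead of lactonising, or the enolised diketo ester could be over-oxidised. Fallback, from 5 back to 10, bringing in the C4 oxygen already methylated: 6 with HC(OMe)3 and catalytic H2SO4 would give methyl (E)-3-methoxy-2-methylbut-2-enoate F7. Its γ-lithio dienolate (LiN(i-Pr)2, THF, −78 °C) would add to 5 in a vinylogous aldol reaction, quenched cold with AcOH before lactonisation, to give dimethyl (2E,2'E)-5,5'-(2,4-dimethoxy-6,7-dimethyl-3-oxabicyclo[3.2.0]heptane-6,7-diyl)bis(5-hydroxy-3-methoxy-2-methylpent-2-enoate) F8. Dess–Martin oxidation would give the bis-ketone dimethyl (2E,2'E)-5,5'-(2,4-dimethoxy-6,7-dimethyl-3-oxabicyclo[3.2.0]heptane-6,7-diyl)bis(3-methoxy-2-methyl-5-oxopent-2-enoate) F9, which contains no 1,3-diketone. DBU in THF at rt would close both enol lactones with loss of methanol directly to 10, bypassing 9 and the O-methylation.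

Further compounds
F1 | step 1 | 5,6-dichloro-2,3-dimethylbicyclo[2.2.0]hexane-2,3-dicarboxylic anhydride (anhydride exo) | O=C3[C@@]1(C)[C@H](C5Cl)[C@H](C5Cl)[C@@]1(C)C(=O)O3
F2 | step 1 | 2,3-dimethylbicyclo[2.2.0]hex-5-ene-2,3-dicarboxylic anhydride (anhydride exo) | O=C3[C@@]1(C)[C@H](C5)[C@H](C=5)[C@@]1(C)C(=O)O3
F3 | step 1 | (2,3-dimethylbicyclo[2.2.0]hex-5-ene-2,3-diyl)dimethanol (hydroxymethyls exo) | OC[C@@]1(C)[C@H](C5)[C@H](C=5)[C@@]1(C)CO
F4 | step 1 | 3,4-bis(hydroxymethyl)-3,4-dimethylcyclobutane-1,2-dicarbaldehyde (formyls cis to each other and to the methyls) | OC[C@@]1(C)[C@H](C=O)[C@H](C=O)[C@@]1(C)CO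
F5 | step 4 | dimethyl 2,4-dimethoxy-6,7-dimethyl-3-oxabicyclo[3.2.0]heptane-6,7-dicarboxylate | COC(=O)[C@@]1(C)[C@H](C(OC)O5)[C@H](C5OC)[C@@]1(C)C(=O)OC
F6 | step 4 | N6,N7,2,4-tetramethoxy-N6,N7,6,7-tetramethyl-3-oxabicyclo[3.2.0]heptane-6,7-dicarboxamide | CON(C)C(=O)[C@@]1(C)[C@H](C(OC)O5)[C@H](C5OC)[C@@]1(C)C(=O)N(C)OC
F7 | step 5 | methyl (E)-3-methoxy-2-methylbut-2-enoate | CO/C(C)=C(\C)C(=O)OC
F8 | step 5 | dimethyl (2E,2'E)-5,5'-(2,4-dimethoxy-6,7-dimethyl-3-oxabicyclo[3.2.0]heptane-6,7-diyl)bis(5-hydroxy-3-methoxy-2-methylpent-2-enoate) | COC(=O)/C(C)=C(/OC)CC(O)[C@@]1(C)[C@H](C(OC)O5)[C@H](C5OC)[C@@]1(C)C(O)C/C(OC)=C(/C)C(=O)OC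
F9 | step 5 | dimethyl (2E,2'E)-5,5'-(2,4-dimethoxy-6,7-dimethyl-3-oxabicyclo[3.2.0]heptane-6,7-diyl)bis(3-methoxy-2-methyl-5-oxopent-2-enoate) | COC(=O)/C(C)=C(/OC)CC(=O)[C@@]1(C)[C@H](C(OC)O5)[C@H](C5OC)[C@@]1(C)C(=O)C/C(OC)=C(/C)C(=O)OC
A1 | direct plan | (E)-3-(4-methoxy-3-methyl-2-oxo-2H-pyran-6-yl)but-2-enoic acid | C/C(=C\C(=O)O)c1cc(OC)c(C)c(=O)o1
A2 | direct plan | naphthalene-1,8-diyl bis[(2E)-3-(4-methoxy-3-methyl-2-oxo-2H-pyran-6-yl)but-2-enoate] | C/C(=C\C(=O)Oc1cccc2cccc(OC(=O)/C=C(\C)c3cc(OC)c(C)c(=O)o3)c12)c1cc(OC)c(C)c(=O)o1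
A3 | direct plan | naphthalene-1,8-diyl (1R,2S,3R,4S)-3,4-bis(4-methoxy-3-methyl-2-oxo-2H-pyran-6-yl)-3,4-dimethylcyclobutane-1,2-dicarboxylate (cyclic diester) | COc1cc([C@@]2(C)[C@H](C(=O)Oc3cccc4cccc(O6)c34)[C@H](C6=O)[C@@]2(C)c2cc(OC)c(C)c(=O)o2)oc(=O)c1C
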